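The runs stem from a simulated flask on assumed constants, noise included.

Monomer in chains came first, and the meeting took the clean case as the zero of the scale: the balance in which monomer in chains equals the whole charge of free monomer.

in all of them: initiator 0.20 mM

|  | free monomer | protic impurity | remark | time |
|---|---|---|---|---|
| eta | 28 mM (fed, over 12 min) | 2 mM | run made earlier |  |
| beta | 44 mM (fed, over 12 min) | 2 mM | run made earlier |  |
| flask | 20 mM (fed, over 12 min) | 2.00 mM |  | 2.0 h |

| run | time / h | monomer in chains / % | free monomer / % |
|---|---|---|---|
| eta | 0.417 | 39.7 | 52.6 |
| eta | 0.833 | 70.3 | 22.6 |
| eta | 1.33 | 84.8 | 7.9 |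
| eta | 1.50 | 86.9 | 6.5 |
| eta | 2.00 | 90.8 | 1.7 |
| eta | 2.50 | 92.4 | 1.3 |
| beta | 0.167 | 9.5 | 68.6 |
| beta | 0.500 | 53.5 | 42.5 |
| beta | 0.833 | 75.9 | 19.7 |
| beta | 1.33 | 88.2 | 6.3 |
| beta | 2.00 | 93.6 | 2.6 |
| beta | 2.50 | 94.4 | 0.9 |

(scatter of a reading: 0.5 percentage points)

- the average divides the monomer in chains by the number of chains begun, living and dead together
- the analysis behind the earlier runs scatters by 0.5 percentage points, standard deviation
- steps under discussion: free monomer + initiator -> living end + monomer in chains; free monomer + living end -> monomer in chains + living end; 2 initiator -> spent initiator; protic impurity + free monomer -> quenched substrate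
- the earlier runs do not show the number of chains; that part of a forecast is a guess
- percentages count the whole charge, also what has not yet gone in

* average number of monomer units in a chain (chains begun, living or dead) at 2.0 h
* part of the free monomer that has reacted at 2.0 h

The first speaker argued that each protic impurity costs one free monomer, so the loss from the clean case should be a fixed amount, not a fixed percentage. She pointed to the last rows: the eta run lacked 1.76 mM and the beta run 2.07 mM, against 2 mM of impurity charged in each. She proposed f = 1 − c_H/c_M, with c_H the impurity charge and c_M the monomer charge. For the new flask this gives 90.0 %, the ceiling share: the part of the charge that can reach chains, here 18.0 mM.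

The second speaker objected that c is not capped by f, since c counts quenched monomer too and must be read from the free monomer left. This was accepted. The third speaker noted that the runs do not show the number of chains; with one chain per initiator, the ceiling would give 90.0 units, and the same monomer in chains shared among fewer chains would give longer ones. The meeting committed to one statement: late on, monomer in chains plus free monomer equals f.

The forecast gave c 97.4 % (96.4 % to 98.3 %) and dp 145 (95 to 230), holding that “the impurity removes 2 mM of monomer quickly”.

The flask gives c 97.5 % and dp 132.

    free monomer + initiator → living end + monomer in chains (k = 19.5 /M/min)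
    free monomer + living end → monomer in chains + living end, rate k2*[living end]*[free monomer] (k = 242 /M/min)
    2 initiator → spent initiator (k = 243 /M/min)
    protic impurity + free monomer → quenched substrate (k = 105 /M/min)

At 2.00 h the flask holds 87.5 % in chains and 2.54 % free, together 90.0 %, close to f. The neighbour with 0.12 mM of initiator holds 82.4 % and 7.64 %, together 90.0 %, at dp 180. The flask is not yet at rest, with its 2.54 % of free monomer still there; by the step into chains, pseudo-first-order on 0.133 mM of living ends, the half-life of free monomer then is 0.36 h, short against 2.0 h. By 20.0 h living ends still stand at 0.133 mM, free monomer is at 0 %, monomer in chains has reached 90.0 %, c is 100 %, and dp has risen to 136.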